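**Retrosynthetic overview**
- Target ⇐ aryl silyl ether carrying a side-chain chlorohydrin (last moves: tertiary C–OH → C–Br, desilylation). Rings A and B, with C5, C9 and C10, are bought in andrographolide 1.
- C4 quaternary centre ⇐ 3-oxo-19-al of the trimmed core: retro-Claisen deformylation, then enolate alkylation anti to the C10 methyl with a chloro-iodide made from (S)-α-hydroxy-γ-butyrolactone 2, which supplies the CHCl centre. C3–Br ⇐ ketone (axial alcohol, inversion).
- Key step: the dibromophenol ring ⇐ [4+2]/retro-[4+2] (loss of CO2) between 3,5-dibromo-2H-pyran-2-one 3 and a siloxyalkyne grown from the C12 aldehyde left by ozonolysis of 1.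
- Ring order: rings A/B are bought; the aromatic ring is the only ring made, by the cycloaddition, late in the sequence.

Assumption: 1, 2 and 3 are purchased; decalin positions follow the labdane numbering of 1 (ring carbons C1–C10, C11 on C9), α is the face of the C10 methyl, and every decalin compound keeps the 5β-H/9β-H/10α-CH3 trans-decalin of 1.

**Step 1**
Reactants: 1 andrographolide
Product: 4 3α-hydroxy-4α-(hydroxymethyl)-4β-methyl-9α-(2-oxoethyl)decalin-8-one
Conditions: O3, CH2Cl2/MeOH, −78 °C; then Me2S, −78 °C → rt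
Reagents that add atoms: ozone, O=[O+][O-]
Why: Ozonolysis with reductive work-up cleaves both the 8(17)-methylene and the C12=C13 alkylidene-lactone bond, leaving C5 and C10 untouched and C9 (now α to the ketone) in its favoured equatorial configuration.

**Step 2**
Reactants: 4 3α-hydroxy-4α-(hydroxymethyl)-4β-methyl-9α-(2-oxoethyl)decalin-8-one
Product: 5 3α-hydroxy-4α-(hydroxymethyl)-4β-methyl-9α-(prop-2-ynyl)decalin-8-one
Conditions: dimethyl (1-diazo-2-oxopropyl)phosphonate, K2CO3, MeOH, 0 °C → rt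
Reagents that add atoms: dimethyl (1-diazo-2-oxopropyl)phosphonate, COP(=O)(OC)C(=[N+]=[N-])C(C)=O
Why: Ohira–Bestmann (Seyferth–Gilbert) homologation converts only the aldehyde into the terminal alkyne under mild carbonate conditions that the hindered C8 ketone and the diol tolerate; no stereocentre is formed.

**Step 3**
Reactants: 5 3α-hydroxy-4α-(hydroxymethyl)-4β-methyl-9α-(prop-2-ynyl)decalin-8-one
Product: 6 4α-(hydroxymethyl)-4β-methyl-8-methylene-9α-(prop-2-ynyl)decalin-3α-ol
Conditions: Ph3PCH3Br, KOtBu (5 equiv each), THF, 0 → 65 °C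
Reagents that add atoms: methyltriphenylphosphonium bromide, C[P+](c1ccccc1)(c1ccccc1)c1ccccc1.[Br-]
Why: Wittig methylenation with excess ylide restores the exocyclic alkene at the hindered C8 ketone, and the epimerisable C9 centre keeps its thermodynamically preferred equatorial side chain.

**Step 4**
Reactants: 6 4α-(hydroxymethyl)-4β-methyl-8-methylene-9α-(prop-2-ynyl)decalin-3α-ol
Product: 7 4β-methyl-8-methylene-3-oxo-9α-(prop-2-ynyl)decalin-4α-carbaldehyde
Conditions: Dess–Martin periodinane (2.5 equiv), CH2Cl2, 0 °C → rt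
Reagents that add atoms: none
Why: Dess–Martin oxidation of both hydroxyls gives a non-enolisable β-keto aldehyde that sets up the retro-Claisen step; the C3 centre is deliberately erased and C4 is unchanged.

**Step 5**
Reactants: 2 (S)-3-hydroxydihydrofuran-2(3H)-one
Product: 8 (R)-3-chlorodihydrofuran-2(3H)-one
Conditions: PPh3, CCl4, CH2Cl2, 40 °C
Reagents that add atoms: carbon tetrachloride, ClC(Cl)(Cl)Cl
Why: Appel chlorination is an SN2 displacement α to the lactone carbonyl, so the bought (S)-carbinol gives the (R)-chloride by inversion.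

**Step 6**
Reactants: 8 (R)-3-chlorodihydrofuran-2(3H)-one
Product: 9 (R)-3-chloro-4-methylpentane-1,4-diol
Conditions: MeMgBr (2.5 equiv), THF, −78 → −30 °C; aq. NH4Cl at −30 °C
Reagents that add atoms: methylmagnesium bromide, C[Mg]Br
Why: Double Grignard addition to the activated lactone carbonyl outruns enolisation at low temperature and builds the tertiary alcohol without touching the C–Cl centre, and the cold quench prevents epoxide closure.

**Step 7**
Reactants: 9 (R)-3-chloro-4-methylpentane-1,4-diol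
Product: 10 (R)-3-chloro-5-iodo-2-methylpentan-2-ol
Conditions: I2, PPh3, imidazole, CH2Cl2, 0 °C
Reagents that add atoms: iodine, [I][I]
Why: Appel-type iodination is selective for the primary alcohol over the hindered tertiary one.

**Step 8**
Reactants: 10 (R)-3-chloro-5-iodo-2-methylpentan-2-ol
Product: 11 (R)-[(3-chloro-5-iodo-2-methylpentan-2-yl)oxy]triethylsilane
Conditions: Et3SiOTf, 2,6-lutidine, CH2Cl2, −78 → 0 °C
Reagents that add atoms: triethylsilyl trifluoromethanesulfonate, CC[Si](CC)(CC)OS(=O)(=O)C(F)(F)F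
Why: Silylation of the tertiary alcohol blocks alkoxide formation, and hence epoxide closure onto the chloride, in the basic steps that follow.

**Step 9**
Reactants: 7 4β-methyl-8-methylene-3-oxo-9α-(prop-2-ynyl)decalin-4α-carbaldehyde, 11 (R)-[(3-chloro-5-iodo-2-methylpentan-2-yl)oxy]triethylsilane
Product: 13 4β-[(3R)-3-chloro-4-methyl-4-(triethylsilyloxy)pentyl]-4α-methyl-8-methylene-9α-(prop-2-ynyl)decalin-3-one, via potassium enolate 12 (not isolated)
Conditions: KOMe (1.0 equiv), THF/DMPU, 0 °C; methyl formate removed in vacuo; then 11, −20 °C → rt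
Reagents that add atoms: none
Why: Retro-Claisen deformylation by methoxide gives the tetrasubstituted C3/C4 enolate regiospecifically, and its SN2 alkylation occurs on the β face, anti to the axial C10 methyl, so the chain ends equatorial and the methyl axial at the new C4 quaternary centre.

**Step 10**
Reactants: 13 4β-[(3R)-3-chloro-4-methyl-4-(triethylsilyloxy)pentyl]-4α-methyl-8-methylene-9α-(prop-2-ynyl)decalin-3-one
Product: 14 4β-[(3R)-3-chloro-4-methyl-4-(triethylsilyloxy)pentyl]-4α-methyl-8-methylene-9α-(prop-2-ynyl)decalin-3β-ol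
Conditions: LiBH(s-Bu)3, THF, −78 °C
Reagents that add atoms: none
Why: The bulky trialkylborohydride attacks the C3 ketone along the equatorial trajectory (substrate-controlled hydride reduction), giving the axial 3β alcohol needed for inversion.

**Step 11**
Reactants: 14 4β-[(3R)-3-chloro-4-methyl-4-(triethylsilyloxy)pentyl]-4α-methyl-8-methylene-9α-(prop-2-ynyl)decalin-3β-ol
Product: 15 3α-bromo-4β-[(3R)-3-chloro-4-methyl-4-(triethylsilyloxy)pentyl]-4α-methyl-8-methylene-9α-(prop-2-ynyl)decalin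
Conditions: PPh3, CBr4, CH2Cl2, 0 → 40 °C
Reagents that add atoms: carbon tetrabromide, BrC(Br)(Br)Br
Why: Appel bromination displaces the axial oxyphosphonium group by SN2 with inversion, so bromine arrives equatorial (3α), where it has no anti-periplanar hydrogen and resists later elimination.

**Step 12**
Reactants: 15 3α-bromo-4β-[(3R)-3-chloro-4-methyl-4-(triethylsilyloxy)pentyl]-4α-methyl-8-methylene-9α-(prop-2-ynyl)decalin
Product: 18 3α-bromo-4β-[(3R)-3-chloro-4-methyl-4-(triethylsilyloxy)pentyl]-4α-methyl-8-methylene-9α-[3-(triisopropylsilyloxy)prop-2-ynyl]decalin, via lithium acetylide 16 (not isolated), via lithium ynolate 17 (not isolated)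
Conditions: LiN(SiMe3)2 (2.2 equiv), t-BuOOH (1.1 equiv), THF, −78 → 0 °C; then i-Pr3SiOTf (2.5 equiv), −78 °C
Reagents that add atoms: tert-butyl hydroperoxide, CC(C)(C)OO; triisopropylsilyl trifluoromethanesulfonate, CC(C)[Si](OS(=O)(=O)C(F)(F)F)(C(C)C)C(C)C
Why: Oxidation of the lithium acetylide by lithium tert-butyl peroxide gives the ynolate (Julia ynolate synthesis), which the bulky silyl triflate traps on oxygen as the siloxyalkyne; the hindered amide base does not touch the equatorial bromide.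

**Step 13**
Reactants: 18 3α-bromo-4β-[(3R)-3-chloro-4-methyl-4-(triethylsilyloxy)pentyl]-4α-methyl-8-methylene-9α-[3-(triisopropylsilyloxy)prop-2-ynyl]decalin, 3 3,5-dibromo-2H-pyran-2-one
Product: 20 {2,4-dibromo-6-[(3α-bromo-4β-[(3R)-3-chloro-4-methyl-4-(triethylsilyloxy)pentyl]-4α-methyl-8-methylenedecalin-9α-yl)methyl]phenoxy}triisopropylsilane, via bicyclic lactone adduct 19 (not isolated)
Conditions: 3 (2 equiv), toluene, 80 °C, sealed tube
Reagents that add atoms: none
Why: Inverse-electron-demand Diels–Alder addition of the electron-rich siloxyalkyne to the electron-poor pyrone (alkyl-bearing carbon to C6, siloxy carbon to C3) and retro-Diels–Alder loss of CO2 build the benzene ring with O, Br, H, Br, H already in the required order; no stereocentre is involved.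

**Step 14**
Reactants: 20 {2,4-dibromo-6-[(3α-bromo-4β-[(3R)-3-chloro-4-methyl-4-(triethylsilyloxy)pentyl]-4α-methyl-8-methylenedecalin-9α-yl)methyl]phenoxy}triisopropylsilane
Product: 21 {2,4-dibromo-6-[(3α-bromo-4β-[(3R)-3-chloro-4-hydroxy-4-methylpentyl]-4α-methyl-8-methylenedecalin-9α-yl)methyl]phenoxy}triisopropylsilane
Conditions: PPTS, MeOH/CH2Cl2, rt
Reagents that add atoms: none
Why: Mild acid methanolysis removes the alkyl triethylsilyl ether, while the acid-stable aryl triisopropylsilyl ether and the exocyclic alkene survive.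

**Step 15**
Reactants: 21 {2,4-dibromo-6-[(3α-bromo-4β-[(3R)-3-chloro-4-hydroxy-4-methylpentyl]-4α-methyl-8-methylenedecalin-9α-yl)methyl]phenoxy}triisopropylsilane
Product: 22 {2,4-dibromo-6-[(3α-bromo-4β-[(3R)-4-bromo-3-chloro-4-methylpentyl]-4α-methyl-8-methylenedecalin-9α-yl)methyl]phenoxy}triisopropylsilane
Conditions: 1-bromo-N,N,2-trimethylprop-1-en-1-amine, 2,6-di-tert-butylpyridine, CH2Cl2, 0 °C → rt
Reagents that add atoms: 1-bromo-N,N,2-trimethylprop-1-en-1-amine, CC(C)=C(Br)N(C)C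
Why: The α-bromoenamine (Ghosez-type reagent) turns the tertiary alcohol into the bromide through an alkoxyiminium bromide under neutral, HBr-free conditions (SN1-type collapse at the non-stereogenic carbon), sparing the exocyclic alkene and leaving the C–Cl centre untouched.

**Step 16**
Reactants: 22 {2,4-dibromo-6-[(3α-bromo-4β-[(3R)-4-bromo-3-chloro-4-methylpentyl]-4α-methyl-8-methylenedecalin-9α-yl)methyl]phenoxy}triisopropylsilane
Product: 23 2,4-dibromo-6-[(3α-bromo-4β-[(3R)-4-bromo-3-chloro-4-methylpentyl]-4α-methyl-8-methylenedecalin-9α-yl)methyl]phenol (CNP0262552.2)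
Conditions: Bu4NF, AcOH, THF, 0 °C
Reagents that add atoms: none
Why: Fluoride desilylation frees the phenol, and the acetic acid buffer suppresses E2 loss of the tertiary bromide.

**Compound list**
1 | andrographolide | C=C1CC[C@@H]2[C@](C)(CO)[C@H](O)CC[C@@]2(C)[C@@H]1C/C=C/3\[C@@H](COC3=O)O | starting material
2 | (S)-3-hydroxydihydrofuran-2(3H)-one [(S)-α-hydroxy-γ-butyrolactone] | O=C1OCC[C@@H]1O | starting material
3 | 3,5-dibromo-2H-pyran-2-one | O=C1OC=C(Br)C=C1Br | starting material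
4 | 3α-hydroxy-4α-(hydroxymethyl)-4β-methyl-9α-(2-oxoethyl)decalin-8-one | O=C1CC[C@@H]2[C@](C)(CO)[C@H](O)CC[C@@]2(C)[C@@H]1CC=O | intermediate
5 | 3α-hydroxy-4α-(hydroxymethyl)-4β-methyl-9α-(prop-2-ynyl)decalin-8-one | O=C1CC[C@@H]2[C@](C)(CO)[C@H](O)CC[C@@]2(C)[C@@H]1CC#C | intermediate
6 | 4α-(hydroxymethyl)-4β-methyl-8-methylene-9α-(prop-2-ynyl)decalin-3α-ol | C=C1CC[C@@H]2[C@](C)(CO)[C@H](O)CC[C@@]2(C)[C@@H]1CC#C | intermediate
7 | 4β-methyl-8-methylene-3-oxo-9α-(prop-2-ynyl)decalin-4α-carbaldehyde | C=C1CC[C@@H]2[C@](C)(C=O)C(=O)CC[C@@]2(C)[C@@H]1CC#C | intermediate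
8 | (R)-3-chlorodihydrofuran-2(3H)-one | O=C1OCC[C@H]1Cl | intermediate
9 | (R)-3-chloro-4-methylpentane-1,4-diol | OCC[C@@H](Cl)C(C)(C)O | intermediate
10 | (R)-3-chloro-5-iodo-2-methylpentan-2-ol | ICC[C@@H](Cl)C(C)(C)O | intermediate
11 | (R)-[(3-chloro-5-iodo-2-methylpentan-2-yl)oxy]triethylsilane | ICC[C@@H](Cl)C(C)(C)O[Si](CC)(CC)CC | intermediate
12 | potassium 4-methyl-8-methylene-9α-(prop-2-ynyl)decal-3-en-3-olate | C=C1CC[C@@H]2C(C)=C([O-])CC[C@@]2(C)[C@@H]1CC#C.[K+] | intermediate (not isolated)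
13 | 4β-[(3R)-3-chloro-4-methyl-4-(triethylsilyloxy)pentyl]-4α-methyl-8-methylene-9α-(prop-2-ynyl)decalin-3-one | C=C1CC[C@@H]2[C@@](C)(CC[C@@H](Cl)C(C)(C)O[Si](CC)(CC)CC)C(=O)CC[C@@]2(C)[C@@H]1CC#C | intermediate
14 | 4β-[(3R)-3-chloro-4-methyl-4-(triethylsilyloxy)pentyl]-4α-methyl-8-methylene-9α-(prop-2-ynyl)decalin-3β-ol (axial OH) | C=C1CC[C@@H]2[C@@](C)(CC[C@@H](Cl)C(C)(C)O[Si](CC)(CC)CC)[C@@H](O)CC[C@@]2(C)[C@@H]1CC#C | intermediate
15 | 3α-bromo-4β-[(3R)-3-chloro-4-methyl-4-(triethylsilyloxy)pentyl]-4α-methyl-8-methylene-9α-(prop-2-ynyl)decalin (equatorial Br) | C=C1CC[C@@H]2[C@@](C)(CC[C@@H](Cl)C(C)(C)O[Si](CC)(CC)CC)[C@H](Br)CC[C@@]2(C)[C@@H]1CC#C | intermediate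
16 | lithium acetylide of 15 | C=C1CC[C@@H]2[C@@](C)(CC[C@@H](Cl)C(C)(C)O[Si](CC)(CC)CC)[C@H](Br)CC[C@@]2(C)[C@@H]1CC#[C-].[Li+] | intermediate (not isolated)
17 | lithium ynolate (9α-CH2–C≡C–OLi) derived from 15 | C=C1CC[C@@H]2[C@@](C)(CC[C@@H](Cl)C(C)(C)O[Si](CC)(CC)CC)[C@H](Br)CC[C@@]2(C)[C@@H]1CC#C[O-].[Li+] | intermediate (not isolated)
18 | 3α-bromo-4β-[(3R)-3-chloro-4-methyl-4-(triethylsilyloxy)pentyl]-4α-methyl-8-methylene-9α-[3-(triisopropylsilyloxy)prop-2-ynyl]decalin | C=C1CC[C@@H]2[C@@](C)(CC[C@@H](Cl)C(C)(C)O[Si](CC)(CC)CC)[C@H](Br)CC[C@@]2(C)[C@@H]1CC#CO[Si](C(C)C)(C(C)C)C(C)C | intermediate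
19 | 4,7-dibromo-6-(decalin-9α-ylmethyl)-5-(triisopropylsilyloxy)-2-oxabicyclo[2.2.2]octa-5,7-dien-3-one, decalin as in 18, both bridgehead diastereomers | C=C1CC[C@@H]2[C@@](C)(CC[C@@H](Cl)C(C)(C)O[Si](CC)(CC)CC)[C@H](Br)CC[C@@]2(C)[C@@H]1CC3=C(O[Si](C(C)C)(C(C)C)C(C)C)C4(Br)C=C(Br)C3OC4=O | intermediate (not isolated)
20 | {2,4-dibromo-6-[(3α-bromo-4β-[(3R)-3-chloro-4-methyl-4-(triethylsilyloxy)pentyl]-4α-methyl-8-methylenedecalin-9α-yl)methyl]phenoxy}triisopropylsilane | C=C1CC[C@@H]2[C@@](C)(CC[C@@H](Cl)C(C)(C)O[Si](CC)(CC)CC)[C@H](Br)CC[C@@]2(C)[C@@H]1Cc1cc(Br)cc(Br)c1O[Si](C(C)C)(C(C)C)C(C)C | intermediate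
21 | {2,4-dibromo-6-[(3α-bromo-4β-[(3R)-3-chloro-4-hydroxy-4-methylpentyl]-4α-methyl-8-methylenedecalin-9α-yl)methyl]phenoxy}triisopropylsilane | C=C1CC[C@@H]2[C@@](C)(CC[C@@H](Cl)C(C)(C)O)[C@H](Br)CC[C@@]2(C)[C@@H]1Cc1cc(Br)cc(Br)c1O[Si](C(C)C)(C(C)C)C(C)C | intermediate
22 | {2,4-dibromo-6-[(3α-bromo-4β-[(3R)-4-bromo-3-chloro-4-methylpentyl]-4α-methyl-8-methylenedecalin-9α-yl)methyl]phenoxy}triisopropylsilane | C=C1CC[C@@H]2[C@@](C)(CC[C@@H](Cl)C(C)(C)Br)[C@H](Br)CC[C@@]2(C)[C@@H]1Cc1cc(Br)cc(Br)c1O[Si](C(C)C)(C(C)C)C(C)C | intermediate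
23 | 2,4-dibromo-6-[(3α-bromo-4β-[(3R)-4-bromo-3-chloro-4-methylpentyl]-4α-methyl-8-methylenedecalin-9α-yl)methyl]phenol (CNP0262552.2) | C=C1CC[C@@H]2[C@@](C)(CC[C@@H](Cl)C(C)(C)Br)[C@H](Br)CC[C@@]2(C)[C@@H]1Cc1cc(Br)cc(Br)c1O | target

**Totals**
Total step count: 16. Longest linear sequence: 12 steps (1 → 23 through steps 1–4 and 9–16; the branch from 2 through steps 5–16 is equally long).

**Steps most likely to fail**

Step 9. The hindered tetrasubstituted enolate meets an unactivated primary iodide, so O-alkylation or proton transfer may dominate. Fallback: separate enolate generation from the formyl chemistry. Setting out from 7, K2CO3/MeOH removes the formyl group and gives 4β-methyl-8-methylene-9α-(prop-2-ynyl)decalin-3-one F1. Me3SiCl/NaI/Et3N in MeCN converts it into the more substituted silyl enol ether 4-methyl-8-methylene-9α-(prop-2-ynyl)-3-(trimethylsilyloxy)decal-3-ene F2, which is purified. MeLi in THF/DMPU then releases a salt-free lithium enolate that is alkylated with 11, coming back to the route at 13.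

Step 11. This is an SN2 displacement at a neopentylic carbon, so elimination to the 2-ene or a methyl shift may win. Fallback without substitution at C3: setting out from 13, hydrazine gives the hydrazone of 13 F3. N-Bromosuccinimide/pyridine oxidises it to the 3,3-dibromo analogue of 15 F4. Bu3SnH (1 equiv)/Et3B at −78 °C removes one bromine; the α-bromo radical takes hydrogen on the open β face, so the remaining bromine is equatorial (3α). This comes back to the route at 15.

Step 13. The siloxyalkyne may rearrange to a silylketene before it adds to the pyrone; this pairing is also untested on a substrate of this size. Fallback with a thermally robust 2π partner: setting out from 15, the ynolate 17 is made as in step 12 but quenched with water, giving the homologous 3-(decalin-9α-yl)propanoic acid F5. LiN(SiMe3)2/Me3SiCl converts it into the bis(trimethylsilyl) ketene acetal of F5 F6, which adds to 3 with the same polarity. Loss of CO2 and Me3SiOH, then aqueous work-up, gives the free phenol corresponding to 20 F7. i-Pr3SiOTf/2,6-lutidine then comes back to the route at 20.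

Further compounds
F1 | step 9 | 4β-methyl-8-methylene-9α-(prop-2-ynyl)decalin-3-one | C=C1CC[C@@H]2[C@@H](C)C(=O)CC[C@@]2(C)[C@@H]1CC#C
F2 | step 9 | 4-methyl-8-methylene-9α-(prop-2-ynyl)-3-(trimethylsilyloxy)decal-3-ene | C=C1CC[C@@H]2C(C)=C(O[Si](C)(C)C)CC[C@@]2(C)[C@@H]1CC#C
F3 | step 11 | hydrazone of 13 | C=C1CC[C@@H]2[C@@](C)(CC[C@@H](Cl)C(C)(C)O[Si](CC)(CC)CC)C(=NN)CC[C@@]2(C)[C@@H]1CC#C
F4 | step 11 | 3,3-dibromo analogue of 15 | C=C1CC[C@@H]2[C@@](C)(CC[C@@H](Cl)C(C)(C)O[Si](CC)(CC)CC)C(Br)(Br)CC[C@@]2(C)[C@@H]1CC#C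
F5 | step 13 | 3-{3α-bromo-4β-[(3R)-3-chloro-4-methyl-4-(triethylsilyloxy)pentyl]-4α-methyl-8-methylenedecalin-9α-yl}propanoic acid | C=C1CC[C@@H]2[C@@](C)(CC[C@@H](Cl)C(C)(C)O[Si](CC)(CC)CC)[C@H](Br)CC[C@@]2(C)[C@@H]1CCC(=O)O
F6 | step 13 | bis(trimethylsilyl) ketene acetal of F5 | C=C1CC[C@@H]2[C@@](C)(CC[C@@H](Cl)C(C)(C)O[Si](CC)(CC)CC)[C@H](Br)CC[C@@]2(C)[C@@H]1CC=C(O[Si](C)(C)C)O[Si](C)(C)C
F7 | step 13 | 2,4-dibromo-6-[(3α-bromo-4β-[(3R)-3-chloro-4-methyl-4-(triethylsilyloxy)pentyl]-4α-methyl-8-methylenedecalin-9α-yl)methyl]phenol | C=C1CC[C@@H]2[C@@](C)(CC[C@@H](Cl)C(C)(C)O[Si](CC)(CC)CC)[C@H](Br)CC[C@@]2(C)[C@@H]1Cc1cc(Br)cc(Br)c1O
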